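The diaryl ether is cut at the bond between the ring C phenol oxygen and ring B C3 (ring B numbered from its bridge carbon). Ring B carries its hydroxyl on C4, next to that ether carbon. A nitro group standing in for this hydroxyl makes a fluoride on C3 displaceable and is later exchanged for OH. In one operation the ring C phenoxide attacks the fluorinated carbon, forging the aryl–oxygen bond and closing the 16-membered ring. The precursor is the assembled open chain: the ring A–ring D biaryl with both ethylene bridges in place, rings A and D as methyl ethers, ring C as the only free phenol, ring B as a 3-fluoro-4-nitrophenyl group.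

Key step: step 8

Remarks:
- Ring A is the biaryl ring with OH para to the biaryl bond, ring B the ring with OH next to the ether carbon, ring C the para-phenylene ring, and ring D the biaryl ring with OH ortho to the biaryl bond.
- Compounds 1, 3, 7 and 10 are assumed to be purchasable.
- The target SMILES defines no stereo element; the tri-ortho-substituted biaryl axis forms racemic and is left unspecified.

Step 1
Reactants: 1 4-(benzyloxy)benzyl chloride
Product: 2 [4-(benzyloxy)benzyl]triphenylphosphonium chloride
Conditions: PPh3, toluene, reflux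
Reagents that add atoms: triphenylphosphine, c1ccc(cc1)P(c1ccccc1)c1ccccc1
Why: SN2 quaternisation of PPh3 by an electron-rich benzylic chloride (phosphonium salt formation) is reliable, and the salt should crystallise from toluene.

Step 2
Reactants: 2 [4-(benzyloxy)benzyl]triphenylphosphonium chloride; 3 2-bromo-3-methoxybenzaldehyde
Product: 5 1-{2-[4-(benzyloxy)phenyl]ethenyl}-2-bromo-3-methoxybenzene (E/Z mixture), via phosphorus ylide 4 (not isolated)
Conditions: KOtBu, THF, 0 °C; then 3, 0 °C to rt
Reagents that add atoms: none
Why: Wittig olefination of the aldehyde by the semi-stabilised benzylic ylide should proceed cleanly because aryl bromide and benzyl ether are inert to ylide and alkoxide, and the E/Z ratio is irrelevant since the double bond is saturated in step 3.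

Step 3
Reactants: 5 1-{2-[4-(benzyloxy)phenyl]ethenyl}-2-bromo-3-methoxybenzene
Product: 6 1-{2-[4-(benzyloxy)phenyl]ethyl}-2-bromo-3-methoxybenzene
Conditions: TsNHNH2, NaOAc, THF/H2O, reflux
Reagents that add atoms: none
Why: Diimide reduction, in which diimide released from the sulfonyl hydrazide transfers two hydrogens to the nonpolar C=C bond in a concerted syn fashion, should leave the C–Br bond and the benzyl ether untouched, unlike hydrogenation over palladium.

Step 4
Reactants: 6 1-{2-[4-(benzyloxy)phenyl]ethyl}-2-bromo-3-methoxybenzene; 7 2-formyl-4-methoxyphenylboronic acid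
Product: 8 6'-{2-[4-(benzyloxy)phenyl]ethyl}-2',4-dimethoxy-[1,1'-biphenyl]-2-carbaldehyde
Conditions: Pd(OAc)2 (cat.), SPhos, K3PO4, toluene/H2O, 100 °C
Reagents that add atoms: none
Why: Suzuki–Miyaura coupling with the bulky electron-rich SPhos ligand should force oxidative addition into the doubly ortho-substituted bromide and reductive elimination to the tri-ortho-substituted biaryl, an excess of 7 offsetting its protodeboronation.

Step 5
Reactants: 8 6'-{2-[4-(benzyloxy)phenyl]ethyl}-2',4-dimethoxy-[1,1'-biphenyl]-2-carbaldehyde
Product: 9 2-{2-[4-(benzyloxy)phenyl]ethyl}-2'-ethenyl-4',6-dimethoxy-1,1'-biphenyl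
Conditions: Ph3PCH3Br, KOtBu, THF, 0 °C to rt
Reagents that add atoms: methyltriphenylphosphonium bromide, C[P+](c1ccccc1)(c1ccccc1)c1ccccc1.[Br-]
Why: Wittig methylenation of an aryl aldehyde with the non-stabilised ylide is fast even beside the hindered biaryl axis, and the aldehyde is the only electrophile in 8.

Step 6
Reactants: 9 2-{2-[4-(benzyloxy)phenyl]ethyl}-2'-ethenyl-4',6-dimethoxy-1,1'-biphenyl; 10 4-bromo-2-fluoro-1-nitrobenzene
Product: 12 2-{2-[4-(benzyloxy)phenyl]ethyl}-2'-[2-(3-fluoro-4-nitrophenyl)ethyl]-4',6-dimethoxy-1,1'-biphenyl, via B-alkyl-9-BBN borane 11 (not isolated)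
Conditions: 9-BBN, THF, 0 °C to rt; then 10, PdCl2(dppf) (cat.), K3PO4, DMF/H2O, rt
Reagents that add atoms: none
Why: Anti-Markovnikov hydroboration of the styrene followed by B-alkyl Suzuki–Miyaura coupling should install the saturated bridge directly, since the bromide para to the nitro group adds rapidly to zerovalent palladium at room temperature while phosphate is too weak a nucleophile to displace the activated fluoride, so no alkene has to be reduced beside the nitro group.

Step 7
Reactants: 12 2-{2-[4-(benzyloxy)phenyl]ethyl}-2'-[2-(3-fluoro-4-nitrophenyl)ethyl]-4',6-dimethoxy-1,1'-biphenyl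
Product: 13 4-(2-{2'-[2-(3-fluoro-4-nitrophenyl)ethyl]-4',6-dimethoxy-[1,1'-biphenyl]-2-yl}ethyl)phenol
Conditions: BCl3, pentamethylbenzene, CH2Cl2, −78 °C; then H2O
Reagents that add atoms: none
Why: Lewis acid debenzylation, in which BCl3 ionises the aryl benzyl ether and pentamethylbenzene traps the benzyl cation by Friedel–Crafts alkylation, should spare the aryl methyl ethers, the nitro group and the C–F bond and forms no phenoxide that could start SNAr prematurely.

Step 8
Reactants: 13 4-(2-{2'-[2-(3-fluoro-4-nitrophenyl)ethyl]-4',6-dimethoxy-[1,1'-biphenyl]-2-yl}ethyl)phenol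
Product: 15 macrocyclic nitro diaryl ether (ring C oxygen bonded to ring B C3, NO2 on ring B C4, OMe on rings A and D), via caesium phenoxide 14 (not isolated)
Conditions: Cs2CO3, DMF (0.005 M, slow addition of 13), rt
Reagents that add atoms: none
Why: Cs2CO3 deprotonates the ring C phenol, the phenoxide oxygen adds to the fluorine-bearing ring B carbon to give a Meisenheimer adduct whose charge rests on the ortho nitro group, and loss of fluoride restores the arene (addition–elimination SNAr). The closest known reaction type is the intramolecular cycloetherification of phenoxides onto ortho-fluoronitroarenes that closes macrocyclic diaryl ethers in cyclopeptides and diarylheptanoids at room temperature. The 16-membered ring is closed end to end by this single C–O bond, the preformed biaryl and the two saturated bridges holding the phenoxide and the C–F carbon on the same side of the chain. No stereocentre is created, and any twist of the biaryl axis would arise in both senses. Ring closure must outrun chain growth, which high dilution with slow addition and the fast addition to the activated arene should secure. Regiochemistry is not in question because 13 holds one acidic phenol and one activated fluoride while rings A and D stay masked as methyl ethers.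

Step 9
Reactants: 15 macrocyclic nitro diaryl ether
Product: 16 macrocyclic amino diaryl ether (NH2 on ring B C4)
Conditions: H2 (1 atm), Pd/C, EtOAc/EtOH, rt
Reagents that add atoms: none
Why: Heterogeneous catalytic hydrogenation of the nitroarene to the aniline should be clean because the molecule now holds no halide, benzyl ether or alkene.

Step 10
Reactants: 16 macrocyclic amino diaryl ether
Product: 18 dimethyl ether of the target (free OH on ring B C4, OMe on rings A and D), via arenediazonium hydrogensulfate 17 (not isolated)
Conditions: NaNO2, H2SO4, AcOH/H2O, 0 °C; then Cu(NO3)2 (excess), Cu2O, H2O, rt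
Reagents that add atoms: water, O
Why: Diazotisation followed by copper-mediated hydroxydediazoniation (Sandmeyer-type) should give the phenol at room temperature, since monovalent copper reduces the diazonium ion to the aryl radical and aquated divalent copper in large excess captures it faster than it can attack ring C or abstract hydrogen, returning monovalent copper.

Step 11
Reactants: 18 dimethyl ether of the target
Product: 19 target
Conditions: BBr3, CH2Cl2, −78 °C to rt; then H2O
Reagents that add atoms: none
Why: BBr3 ether cleavage, in which boron coordinates each methoxy oxygen and bromide removes the methyl group by SN2, should free both phenols while the diaryl ether, which has no sp3 carbon on oxygen, and the biaryl stay intact.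

Compound list
1 | 4-(benzyloxy)benzyl chloride | ClCc1ccc(OCc2ccccc2)cc1 | starting material
2 | [4-(benzyloxy)benzyl]triphenylphosphonium chloride | [Cl-].c1ccc(cc1)COc1ccc(C[P+](c2ccccc2)(c2ccccc2)c2ccccc2)cc1 | intermediate
3 | 2-bromo-3-methoxybenzaldehyde | COc1cccc(C=O)c1Br | starting material
4 | [4-(benzyloxy)benzylidene]triphenylphosphorane | c1ccc(cc1)COc1ccc(C=P(c2ccccc2)(c2ccccc2)c2ccccc2)cc1 | intermediate (not isolated)
5 | 1-{2-[4-(benzyloxy)phenyl]ethenyl}-2-bromo-3-methoxybenzene, E/Z mixture, geometry left open | COc1cccc(C=Cc2ccc(OCc3ccccc3)cc2)c1Br | intermediate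
6 | 1-{2-[4-(benzyloxy)phenyl]ethyl}-2-bromo-3-methoxybenzene | COc1cccc(CCc2ccc(OCc3ccccc3)cc2)c1Br | intermediate
7 | 2-formyl-4-methoxyphenylboronic acid | COc1ccc(B(O)O)c(C=O)c1 | starting material
8 | 6'-{2-[4-(benzyloxy)phenyl]ethyl}-2',4-dimethoxy-[1,1'-biphenyl]-2-carbaldehyde | COc1ccc(c(C=O)c1)-c1c(OC)cccc1CCc1ccc(OCc2ccccc2)cc1 | intermediate
9 | 2-{2-[4-(benzyloxy)phenyl]ethyl}-2'-ethenyl-4',6-dimethoxy-1,1'-biphenyl | COc1ccc(c(C=C)c1)-c1c(OC)cccc1CCc1ccc(OCc2ccccc2)cc1 | intermediate
10 | 4-bromo-2-fluoro-1-nitrobenzene | O=[N+]([O-])c1ccc(Br)cc1F | starting material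
11 | 9-alkyl-9-borabicyclo[3.3.1]nonane from 9, boron on the terminal carbon | COc1ccc(c(CCB2C3CCCC2CCC3)c1)-c1c(OC)cccc1CCc1ccc(OCc2ccccc2)cc1 | intermediate (not isolated)
12 | 2-{2-[4-(benzyloxy)phenyl]ethyl}-2'-[2-(3-fluoro-4-nitrophenyl)ethyl]-4',6-dimethoxy-1,1'-biphenyl | COc1ccc(c(c1)CCc1ccc([N+](=O)[O-])c(F)c1)-c1c(OC)cccc1CCc1ccc(OCc2ccccc2)cc1 | intermediate
13 | 4-(2-{2'-[2-(3-fluoro-4-nitrophenyl)ethyl]-4',6-dimethoxy-[1,1'-biphenyl]-2-yl}ethyl)phenol (seco fluoronitroarene phenol) | COc1ccc(c(c1)CCc1ccc([N+](=O)[O-])c(F)c1)-c1c(OC)cccc1CCc1ccc(O)cc1 | intermediate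
14 | caesium phenoxide of 13 | COc1ccc(c(c1)CCc1ccc([N+](=O)[O-])c(F)c1)-c1c(OC)cccc1CCc1ccc([O-])cc1.[Cs+] | intermediate (not isolated)
15 | macrocyclic nitro diaryl ether (16-membered ring, NO2 on ring B C4, OMe on rings A and D) | COc1ccc2c(c1)CCc1ccc([N+](=O)[O-])c(c1)Oc1ccc(cc1)CCc1cccc(OC)c1-2 | intermediate
16 | macrocyclic amino diaryl ether (NH2 on ring B C4) | COc1ccc2c(c1)CCc1ccc(N)c(c1)Oc1ccc(cc1)CCc1cccc(OC)c1-2 | intermediate
17 | macrocyclic arenediazonium hydrogensulfate (N2+ on ring B C4) | COc1ccc2c(c1)CCc1ccc([N+]#N)c(c1)Oc1ccc(cc1)CCc1cccc(OC)c1-2.OS(=O)(=O)[O-] | intermediate (not isolated)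
18 | dimethyl ether of the target (OH on ring B, OMe on rings A and D) | COc1ccc2c(c1)CCc1ccc(O)c(c1)Oc1ccc(cc1)CCc1cccc(OC)c1-2 | intermediate
19 | target | Oc1ccc2c(c1)CCc1ccc(O)c(c1)Oc1ccc(cc1)CCc1cccc(O)c1-2 | target

Total step count: 11
Longest linear sequence: 11 steps (1 to 19)

Steps most likely to fail

Step 8. Chain growth between two molecules may outpace ring closure, or closure may stall because the para-bridged ring C has to bend to reach the ring B carbon. Dimethylamine from DMF may also consume the fluoride. The fallback sets out from 8 and comes back at 16. It forms the diaryl ether between two molecules and closes the ring at the ring A–ring B bridge instead. Debenzylation of 8 with BCl3 and pentamethylbenzene in CH2Cl2 at −78 °C should give 6'-[2-(4-hydroxyphenyl)ethyl]-2',4-dimethoxybiphenyl-2-carbaldehyde F1. Intermolecular SNAr of its phenoxide (K2CO3, DMF, rt) on (3-fluoro-4-nitrophenyl)methanol should give the diaryl ether benzylic alcohol F2. CBr4 and PPh3 in CH2Cl2 should convert it into the benzylic bromide F3, and PPh3 in toluene into the phosphonium bromide F4. Slow addition of F4 to K2CO3 and 18-crown-6 in CH2Cl2 at high dilution generates the nitro-stabilised ylide F5. This should close the ring by intramolecular Wittig reaction onto the ring A aldehyde, giving the macrocyclic nitrostilbene F6. Hydrogenation over Pd/C then reduces the alkene and the nitro group together and delivers 16.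

Step 6. The activated fluoride may be hydrolysed by the aqueous base, or the alkylborane may lose boron by protonolysis before transmetalation. The fallback sets out from 8 and comes back at 12. NaBH4 in MeOH/THF should reduce 8 to the benzylic alcohol F7. PPh3·HBr in refluxing MeCN should convert it directly into the benzylic phosphonium bromide F8. K2CO3 and 18-crown-6 in CH2Cl2 generate the ylide F9 in the presence of 3-fluoro-4-nitrobenzaldehyde, and Wittig reaction should give the fluoronitrostilbene F10 as an E/Z mixture. Homogeneous hydrogenation with RhCl(PPh3)3 under H2 in THF/t-BuOH should saturate the alkene while sparing nitro group, fluoride and benzyl ether, giving 12.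

Step 10. The aryl radical may be diverted into hydrodediazoniation or into Pschorr-type closure onto ring C before oxygen is delivered. The diazonium ion may also couple with electron-rich rings. The fallback sets out from 16 and comes back at 18. The solution of 17 prepared as in step 10 is poured into aqueous KI, which should give the macrocyclic aryl iodide F11. Palladium-catalysed hydroxylation of the iodide (Pd2(dba)3, t-BuXPhos, KOH, 1,4-dioxane/H2O, 100 °C) should then give 18.

Further compounds
F1 | step 8 | 6'-[2-(4-hydroxyphenyl)ethyl]-2',4-dimethoxybiphenyl-2-carbaldehyde | COc1ccc(c(C=O)c1)-c1c(OC)cccc1CCc1ccc(O)cc1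
F2 | step 8 | 6'-(2-{4-[5-(hydroxymethyl)-2-nitrophenoxy]phenyl}ethyl)-2',4-dimethoxybiphenyl-2-carbaldehyde | COc1ccc(c(C=O)c1)-c1c(OC)cccc1CCc1ccc(Oc2cc(CO)ccc2[N+](=O)[O-])cc1
F3 | step 8 | 6'-(2-{4-[5-(bromomethyl)-2-nitrophenoxy]phenyl}ethyl)-2',4-dimethoxybiphenyl-2-carbaldehyde | COc1ccc(c(C=O)c1)-c1c(OC)cccc1CCc1ccc(Oc2cc(CBr)ccc2[N+](=O)[O-])cc1
F4 | step 8 | benzylic triphenylphosphonium bromide from F3 | COc1ccc(c(C=O)c1)-c1c(OC)cccc1CCc1ccc(Oc2cc(C[P+](c3ccccc3)(c3ccccc3)c3ccccc3)ccc2[N+](=O)[O-])cc1.[Br-]
F5 | step 8 | nitro-stabilised ylide from F4 | COc1ccc(c(C=O)c1)-c1c(OC)cccc1CCc1ccc(Oc2cc(C=P(c3ccccc3)(c3ccccc3)c3ccccc3)ccc2[N+](=O)[O-])cc1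
F6 | step 8 | macrocyclic nitrostilbene (C=C between rings A and B, geometry left open) | COc1ccc2c(c1)C=Cc1ccc([N+](=O)[O-])c(c1)Oc1ccc(cc1)CCc1cccc(OC)c1-2
F7 | step 6 | (6'-{2-[4-(benzyloxy)phenyl]ethyl}-2',4-dimethoxybiphenyl-2-yl)methanol | COc1ccc(c(CO)c1)-c1c(OC)cccc1CCc1ccc(OCc2ccccc2)cc1
F8 | step 6 | benzylic triphenylphosphonium bromide from F7 | COc1ccc(c(C[P+](c2ccccc2)(c2ccccc2)c2ccccc2)c1)-c1c(OC)cccc1CCc1ccc(OCc2ccccc2)cc1.[Br-]
F9 | step 6 | ylide from F8 | COc1ccc(c(C=P(c2ccccc2)(c2ccccc2)c2ccccc2)c1)-c1c(OC)cccc1CCc1ccc(OCc2ccccc2)cc1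
F10 | step 6 | 2-{2-[4-(benzyloxy)phenyl]ethyl}-2'-[2-(3-fluoro-4-nitrophenyl)ethenyl]-4',6-dimethoxy-1,1'-biphenyl, E/Z mixture | COc1ccc(c(C=Cc2ccc([N+](=O)[O-])c(F)c2)c1)-c1c(OC)cccc1CCc1ccc(OCc2ccccc2)cc1
F11 | step 10 | macrocyclic aryl iodide (I on ring B C4) | COc1ccc2c(c1)CCc1ccc(I)c(c1)Oc1ccc(cc1)CCc1cccc(OC)c1-2
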